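**Plan**
1. Numbering: C1 = ring-fusion C(CH3), C2 = CHOH, C3 = CH2, C4 = C(OH)(i-Pr), C5 = ring-fusion CH (ring A = C1–C5); C6 = CH(OAng), C7 = CH2, C8/C9 = epoxide C(CH3)/CH, C10 = CH(OAng) (ring B = C1, C5–C10); β = face of the C1 methyl.
2. Retrosynthesis: after removal of the two angelates, the epoxide oxygen, C8–CH3, C4–i-Pr and C1–CH3, ring B is cut at C5–C6 and C8–C9 into a three-carbon β-silylacryloylsilane (C6–C8) and the methyl-ketone enolate of an acetylcyclopentene (C9, C10, C1–C5).
3. Enabling feature: ring B is a cycloheptane with oxygen on C8 and C10 (1,3 across C9), a heteroatom on C6 and an enolisable carbon (C1) next to C10. This 5-hetero-substituted cycloheptane-1,3-dione pattern is the direct output of a Brook-rearrangement/anionic oxy-Cope (3+4) annulation.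
4. Forward: ring A from (R)-4-silyloxycyclopentenone (steps 1–3); ring B by the annulation, with methylation of the ring-fusion enolate in the same flask (step 7); then C8 methyl enone, C4 carbinol, C6–OH, C10–OH, epoxide, esters and last the C2 carbinol.
5. Stereochemistry: the C4 silyloxy group directs C5; the Z-vinylsilane geometry gives C6 (boat oxy-Cope, then C–Si to C–O with retention); C5 gives C1 (cis fusion); convex-face organocerium addition gives C4; Felkin-type Luche reduction gives C10; C10–OH-directed epoxidation gives C8/C9; C4–OH-directed hydride delivery gives C2.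

Key step: step 7

Remark: read from the SMILES, the ring fusion is cis (C1–CH3 and H5 on the same face) and both esters are (Z)-2-methylbut-2-enoates (angelates); compounds 1, 5 and 20 are taken as commercially available.

Step 1
Reactants: 1 (R)-4-(tert-butyldimethylsilyloxy)cyclopent-2-en-1-one
Product: 2 (R)-4-(tert-butyldimethylsilyloxy)-2-iodocyclopent-2-en-1-one
Conditions: I2, pyridine, CH2Cl2, 0 °C → rt
Reagents that add atoms: iodine, II
Why: α-Iodination of the enone by pyridine addition, iodination of the enolate and elimination is standard for 4-silyloxycyclopentenones and leaves the silyloxy stereocenter (future C4) untouched.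

Step 2
Reactants: 2 (R)-4-(tert-butyldimethylsilyloxy)-2-iodocyclopent-2-en-1-one
Product: 3 (R)-8-(tert-butyldimethylsilyloxy)-6-iodo-1,4-dioxaspiro[4.4]non-6-ene
Conditions: Me3SiOCH2CH2OSiMe3, TMSOTf (cat.), CH2Cl2, −78 → −20 °C
Reagents that add atoms: 1,2-bis(trimethylsilyloxy)ethane, C[Si](C)(C)OCCO[Si](C)(C)C
Why: Noyori ketalization masks the carbonyl (future C2) as a symmetric dioxolane at low temperature without moving the double bond or cleaving the silyl ether.

Step 3
Reactants: 3 (R)-8-(tert-butyldimethylsilyloxy)-6-iodo-1,4-dioxaspiro[4.4]non-6-ene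
Product: 4 1-[(R)-8-(tert-butyldimethylsilyloxy)-1,4-dioxaspiro[4.4]non-6-en-6-yl]ethan-1-one
Conditions: t-BuLi, Et2O, −78 °C; then MeC(O)N(OMe)Me, −78 → 0 °C
Reagents that add atoms: N-methoxy-N-methylacetamide, CC(=O)N(C)OC
Why: Iodine–lithium exchange gives the ketal-flanked vinyllithium (an α-keto vinyl anion equivalent), which the Weinreb amide acylates once to the alkenyl methyl ketone (Weinreb ketone synthesis).

Step 4
Reactants: 5 tert-butyldimethyl(prop-2-yn-1-yloxy)silane
Product: 7 rac-1-(tert-butyldimethylsilyl)-3-(dimethylphenylsilyl)prop-2-yn-1-ol, via C-silylated propargyl ether 6 (not isolated)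
Conditions: n-BuLi, THF, −78 °C; PhMe2SiCl, → 0 °C; then t-BuLi, −78 → −45 °C; AcOH
Reagents that add atoms: chlorodimethylphenylsilane, C[Si](C)(Cl)c1ccccc1
Why: C-Silylation of the lithium acetylide followed by propargylic deprotonation triggers a 1,2-shift of silicon from oxygen to carbon (retro-Brook rearrangement), driven by formation of the alkoxide.

Step 5
Reactants: 7 rac-1-(tert-butyldimethylsilyl)-3-(dimethylphenylsilyl)prop-2-yn-1-ol
Product: 8 rac-(Z)-1-(tert-butyldimethylsilyl)-3-(dimethylphenylsilyl)prop-2-en-1-ol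
Conditions: H2 (1 atm), Pd/CaCO3 poisoned with Pb(OAc)2 (Lindlar catalyst), quinoline, hexane, rt
Reagents that add atoms: none
Why: Lindlar semihydrogenation adds H2 syn to the silylalkyne and gives the Z-vinylsilane whose geometry later defines C6.

Step 6
Reactants: 8 rac-(Z)-1-(tert-butyldimethylsilyl)-3-(dimethylphenylsilyl)prop-2-en-1-ol
Product: 9 (Z)-1-(tert-butyldimethylsilyl)-3-(dimethylphenylsilyl)prop-2-en-1-one
Conditions: Dess–Martin periodinane, pyridine, CH2Cl2, 0 °C, dark
Reagents that add atoms: none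
Why: Dess–Martin oxidation of α-silyl carbinols to acylsilanes proceeds under non-basic conditions that avoid Brook rearrangement and Z-to-E isomerisation.

Step 7
Reactants: 4 1-[(R)-8-(tert-butyldimethylsilyloxy)-1,4-dioxaspiro[4.4]non-6-en-6-yl]ethan-1-one, 9 (Z)-1-(tert-butyldimethylsilyl)-3-(dimethylphenylsilyl)prop-2-en-1-one
Product: 13 cis-fused hydroazulen-10-one with 1β-CH3; 5β-H; C2 dioxolane; 4β-OTBS; 6β-SiMe2Ph; 8-OTBS Δ7-enol ether, via lithium dienolate 10 (not isolated), via divinylcyclopropanolate 11 (not isolated), via ring-fusion lithium enolate 12 (not isolated)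
Conditions: LiN(i-Pr)2, THF, −80 °C; 9, −80 → −30 °C; then MeI, DMPU, −78 → −20 °C
Reagents that add atoms: iodomethane, CI
Why: Enolate 10 adds to the acylsilane carbonyl (C9–C8 bond), a 1,2-Brook shift of silicon to oxygen frees a siloxyallyl anion that closes onto the C10 carbonyl (3-exo-trig) to the cis-divinylcyclopropanolate 11, and an alkoxide-accelerated oxy-Cope shift through a boat transition state breaks C8–C10 and makes C5–C6, so ring B closes by [3,3]-sigmatropic enlargement of the three-membered ring and the resulting C1=C10 lithium enolate 12 is C-methylated in the same flask. The closest known reaction type is the Brook-rearrangement-mediated (3+4) annulation of β-silylacryloylsilanes with lithium enolates of alkenyl methyl ketones, 1-acetylcycloalkenes included, followed by ordinary enolate alkylation. C6 is controlled by alkene geometry: the Z-silyl group lies inside the boat and therefore ends cis to H5, as the stereospecific divinylcyclopropane rearrangement demands. C5 is controlled by the C4 silyloxy group, because the cyclopropanolates should interconvert by ring opening and only the boat with the vinylsilane over the face anti to OTBS is low in energy, and C1 is controlled by C5, MeI entering the enolate on the H5 face away from the new C5–C6 bond to give the cis-fused ring system. The step needs kinetic deprotonation of the acetyl methyl group (LiN(i-Pr)2 at −80 °C, the γ-hydrogen at C4 being hindered), C- over O-methylation, and methylation faster than proton transfer from C9, which low temperature, MeI and DMPU should secure.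

Step 8
Reactants: 13 cis-fused hydroazulen-10-one (bis-silyl stage)
Product: 14 hydroazulene-8,10-dione with 4β-OH; 6β-SiMe2Ph; C2 dioxolane
Conditions: HF·pyridine, pyridine, THF, 0 °C → rt
Reagents that add atoms: none
Why: Fluoride-induced desilylation cleaves the silyl enol ether (to the C8/C10 β-diketone) and the secondary C4 silyl ether, while the C–SiMe2Ph bond and the dioxolane should persist.

Step 9
Reactants: 14 hydroazulene-8,10-dione
Product: 15 8-(trifluoromethanesulfonyloxy)-Δ8-en-10-one with 4β-OH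
Conditions: PhNTf2, i-Pr2NEt, DMAP (cat.), CH2Cl2, 0 °C → rt
Reagents that add atoms: N-phenylbis(trifluoromethanesulfonimide), O=S(=O)(N(c1ccccc1)S(=O)(=O)C(F)(F)F)C(F)(F)F
Why: O-Sulfonylation of the enolised β-diketone should occur at the oxygen on C8, remote from the quaternary C1, as with 4,4-disubstituted cyclic 1,3-diones, and this mild triflating agent spares the free secondary alcohol.

Step 10
Reactants: 15 8-(trifluoromethanesulfonyloxy)-Δ8-en-10-one
Product: 16 8-methyl-Δ8-en-10-one with 4β-OH; 6β-SiMe2Ph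
Conditions: Me2CuLi (excess), Et2O/THF, −78 → −20 °C
Reagents that add atoms: lithium dimethylcuprate, [Li+].C[Cu-]C
Why: Conjugate addition–elimination of the cuprate on the β-sulfonyloxy enone replaces triflate by methyl without touching ketal or silane.

Step 11
Reactants: 16 8-methyl-Δ8-en-10-one with 4β-OH
Product: 17 8-methyl-Δ8-ene-4,10-dione with 6β-SiMe2Ph
Conditions: Dess–Martin periodinane, NaHCO3, CH2Cl2, 0 °C → rt
Reagents that add atoms: none
Why: Dess–Martin oxidation gives the cyclopentanone under neutral conditions that should not epimerise C5, and the β-silyl group at C6 cannot eliminate as an oxygen substituent would.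

Step 12
Reactants: 17 8-methyl-Δ8-ene-4,10-dione
Product: 18 4α-hydroxy-4β-isopropyl-8-methyl-Δ8-en-10-one with 6β-SiMe2Ph
Conditions: i-PrMgCl, CeCl3, THF, −78 °C
Reagents that add atoms: isopropylmagnesium chloride, CC(C)[Mg]Cl
Why: The organocerium reagent should add to the cyclopentanone far faster than to the β,β-disubstituted enone flanked by quaternary C1, without enolisation, entering on the convex β face anti to the C5–C6 bond so that the new C4 hydroxyl is α.

Step 13
Reactants: 18 4α-hydroxy-4β-isopropyl-8-methyl-Δ8-en-10-one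
Product: 19 4α,6β-dihydroxy-4β-isopropyl-8-methyl-Δ8-en-10-one
Conditions: KBr, AcOOH, NaOAc, AcOH, rt
Reagents that add atoms: peracetic acid, CC(=O)OO
Why: Fleming–Tamao oxidation (ipso-bromodesilylation of the phenyl group, then peracid-induced 1,2-shift from silicon to oxygen) converts C6–Si into C6–OH with retention, the electron-poor enone being inert to the peracid.

Step 14
Reactants: 19 4α,6β-dihydroxy enone, 20 angelic acid
Product: 21 6β-angeloyloxy-4α-hydroxy-4β-isopropyl-8-methyl-Δ8-en-10-one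
Conditions: 20, 2,4,6-Cl3C6H2COCl, Et3N, toluene, rt; then 19, 80 °C
Reagents that add atoms: none
Why: Yamaguchi mixed-anhydride esterification without DMAP acylates the only secondary hydroxyl (C6) without isomerising angelate to tiglate, the tertiary C4 hydroxyl being unreactive.

Step 15
Reactants: 21 6β-angeloyloxy enone
Product: 22 6β-angeloyloxy-Δ8-ene-4α,10α-diol (C2 dioxolane)
Conditions: NaBH4, CeCl3·7H2O, MeOH, −78 → −40 °C
Reagents that add atoms: none
Why: Luche reduction gives clean 1,2-reduction of the enone, hydride entering past the C1 methyl and anti to the bulky ketal carbon C2 on the α side of C1 (Felkin-type), which should give the new 10α carbinol.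

Step 16
Reactants: 22 6β-angeloyloxy-Δ8-ene-4α,10α-diol
Product: 23 6β-angeloyloxy-4α,10α-dihydroxy-Δ8-en-2-one
Conditions: PPTS, acetone/H2O, 40 °C
Reagents that add atoms: water, O
Why: Mild acid-catalysed hydrolysis of the dioxolane unmasks the C2 ketone before the acid-sensitive epoxide exists, under conditions that should be too mild to ionise the allylic alcohol.

Step 17
Reactants: 23 6β-angeloyloxy-4α,10α-dihydroxy-Δ8-en-2-one
Product: 24 6β-angeloyloxy-8α,9α-epoxy-4α,10α-dihydroxy-2-one
Conditions: VO(acac)2 (cat.), t-BuOOH, CH2Cl2, 0 °C → rt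
Reagents that add atoms: tert-butyl hydroperoxide, CC(C)(C)OO
Why: Vanadium-catalysed hydroxyl-directed epoxidation delivers oxygen to the trisubstituted C8=C9 bond from the face of the allylic C10 hydroxyl (syn selectivity of cyclic allylic alcohols), setting C8 and C9 as the α-epoxide.

Step 18
Reactants: 24 8α,9α-epoxy-10α-alcohol, 20 angelic acid
Product: 25 6β,10α-bis(angeloyloxy)-8α,9α-epoxy-4α-hydroxy-2-one
Conditions: 20, 2,4,6-Cl3C6H2COCl, Et3N, toluene, rt; then 24, 80 °C
Reagents that add atoms: none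
Why: The same Yamaguchi mixed-anhydride esterification acylates the hindered C10 carbinol under weakly basic conditions that should cause neither Payne rearrangement nor angelate isomerisation.

Step 19
Reactants: 25 6β,10α-bis(angeloyloxy)-8α,9α-epoxy-4α-hydroxy-2-one
Product: 26 target CNP0265715.3
Conditions: Me4NBH(OAc)3, MeCN/AcOH, −30 °C
Reagents that add atoms: none
Why: In this Evans–Saksena reduction the tertiary C4 hydroxyl binds the triacetoxyborohydride and delivers hydride to the α face of the C2 ketone, which should give the 1,3-anti (2β) carbinol while esters and epoxide are inert to this mild reagent.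

**Compound list**
1 | (R)-4-(tert-butyldimethylsilyloxy)cyclopent-2-en-1-one | O=C1C=C[C@H](O[Si](C)(C)C(C)(C)C)C1 | starting material
2 | (R)-4-(tert-butyldimethylsilyloxy)-2-iodocyclopent-2-en-1-one | O=C1C(I)=C[C@H](O[Si](C)(C)C(C)(C)C)C1 | intermediate
3 | (R)-8-(tert-butyldimethylsilyloxy)-6-iodo-1,4-dioxaspiro[4.4]non-6-ene | IC1=C[C@H](O[Si](C)(C)C(C)(C)C)CC12OCCO2 | intermediate
4 | 1-[(R)-8-(tert-butyldimethylsilyloxy)-1,4-dioxaspiro[4.4]non-6-en-6-yl]ethan-1-one (carbons C9, C10, C1–C5) | CC(=O)C1=C[C@H](O[Si](C)(C)C(C)(C)C)CC12OCCO2 | intermediate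
5 | tert-butyldimethyl(prop-2-yn-1-yloxy)silane | C#CCO[Si](C)(C)C(C)(C)C | starting material
6 | tert-butyldimethyl{[3-(dimethylphenylsilyl)prop-2-yn-1-yl]oxy}silane | C[Si](C)(C#CCO[Si](C)(C)C(C)(C)C)c1ccccc1 | intermediate
7 | rac-1-(tert-butyldimethylsilyl)-3-(dimethylphenylsilyl)prop-2-yn-1-ol | OC(C#C[Si](C)(C)c1ccccc1)[Si](C)(C)C(C)(C)C | intermediate
8 | rac-(Z)-1-(tert-butyldimethylsilyl)-3-(dimethylphenylsilyl)prop-2-en-1-ol | OC(/C=C\[Si](C)(C)c1ccccc1)[Si](C)(C)C(C)(C)C | intermediate
9 | (Z)-1-(tert-butyldimethylsilyl)-3-(dimethylphenylsilyl)prop-2-en-1-one (carbons C8, C7, C6) | O=C(/C=C\[Si](C)(C)c1ccccc1)[Si](C)(C)C(C)(C)C | intermediate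
10 | lithium dienolate of 4 (kinetic methyl enolate) | [Li]OC(=C)C1=C[C@H](O[Si](C)(C)C(C)(C)C)CC12OCCO2 | intermediate
11 | lithium cis-1,2-dialkenylcyclopropan-1-olate (ring C8–C9–C10; silyloxy on C8; vinylsilane and cyclopentenyl cis) | [Li]O[C@]3(C[C@]3(O[Si](C)(C)C(C)(C)C)/C=C\[Si](C)(C)c4ccccc4)C1=C[C@H](O[Si](C)(C)C(C)(C)C)CC12OCCO2 | intermediate
12 | lithium C1=C10 enolate of the hydroazulenone (5β-H; 6β-SiMe2Ph; 4β-OTBS; 8-OTBS Δ7) | C[Si](C)(c1ccccc1)[C@H]1C=C(O[Si](C)(C)C(C)(C)C)CC(O[Li])=C2[C@@H]1[C@H](O[Si](C)(C)C(C)(C)C)CC23OCCO3 | intermediate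
13 | cis-fused hydroazulen-10-one: 1β-CH3, 5β-H, C2 ethylene ketal, 4β-OTBS, 6β-SiMe2Ph, 8-OTBS Δ7-enol ether | C[Si](C)(c1ccccc1)[C@H]1C=C(O[Si](C)(C)C(C)(C)C)CC(=O)[C@@]2(C)[C@@H]1[C@H](O[Si](C)(C)C(C)(C)C)CC23OCCO3 | intermediate
14 | hydroazulene-8,10-dione (drawn as diketo tautomer): 4β-OH, 6β-SiMe2Ph, C2 ethylene ketal | C[Si](C)(c1ccccc1)[C@H]1CC(=O)CC(=O)[C@@]2(C)[C@@H]1[C@H](O)CC23OCCO3 | intermediate
15 | 8-(trifluoromethanesulfonyloxy)-Δ8-en-10-one: 4β-OH, 6β-SiMe2Ph, C2 ethylene ketal | C[Si](C)(c1ccccc1)[C@H]1CC(OS(=O)(=O)C(F)(F)F)=CC(=O)[C@@]2(C)[C@@H]1[C@H](O)CC23OCCO3 | intermediate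
16 | 8-methyl-Δ8-en-10-one: 4β-OH, 6β-SiMe2Ph, C2 ethylene ketal | C[Si](C)(c1ccccc1)[C@H]1CC(C)=CC(=O)[C@@]2(C)[C@@H]1[C@H](O)CC23OCCO3 | intermediate
17 | 8-methyl-Δ8-ene-4,10-dione: 6β-SiMe2Ph, C2 ethylene ketal | C[Si](C)(c1ccccc1)[C@H]1CC(C)=CC(=O)[C@@]2(C)[C@@H]1C(=O)CC23OCCO3 | intermediate
18 | 4α-hydroxy-4β-isopropyl-8-methyl-Δ8-en-10-one: 6β-SiMe2Ph, C2 ethylene ketal | C[Si](C)(c1ccccc1)[C@H]1CC(C)=CC(=O)[C@@]2(C)[C@@H]1[C@](O)(C(C)C)CC23OCCO3 | intermediate
19 | 4α,6β-dihydroxy-4β-isopropyl-8-methyl-Δ8-en-10-one, C2 ethylene ketal | O[C@H]1CC(C)=CC(=O)[C@@]2(C)[C@@H]1[C@](O)(C(C)C)CC23OCCO3 | intermediate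
20 | angelic acid, (Z)-2-methylbut-2-enoic acid | C/C=C(/C)C(=O)O | starting material
21 | 6β-angeloyloxy-4α-hydroxy-4β-isopropyl-8-methyl-Δ8-en-10-one, C2 ethylene ketal | C/C=C(/C)C(=O)O[C@H]1CC(C)=CC(=O)[C@@]2(C)[C@@H]1[C@](O)(C(C)C)CC23OCCO3 | intermediate
22 | 6β-angeloyloxy-Δ8-ene-4α,10α-diol, C2 ethylene ketal | C/C=C(/C)C(=O)O[C@H]1CC(C)=C[C@H](O)[C@@]2(C)[C@@H]1[C@](O)(C(C)C)CC23OCCO3 | intermediate
23 | 6β-angeloyloxy-4α,10α-dihydroxy-Δ8-en-2-one | C/C=C(/C)C(=O)O[C@H]1CC(C)=C[C@H](O)[C@@]2(C)[C@@H]1[C@](O)(C(C)C)CC2=O | intermediate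
24 | 6β-angeloyloxy-8α,9α-epoxy-4α,10α-dihydroxy-2-one | C/C=C(/C)C(=O)O[C@H]1C[C@]2(C)O[C@@H]2[C@H](O)[C@@]2(C)[C@@H]1[C@](O)(C(C)C)CC2=O | intermediate
25 | 6β,10α-bis(angeloyloxy)-8α,9α-epoxy-4α-hydroxy-2-one | C/C=C(/C)C(=O)O[C@H]1C[C@]2(C)O[C@@H]2[C@H](OC(=O)/C(C)=C\C)[C@@]2(C)[C@@H]1[C@](O)(C(C)C)CC2=O | intermediate
26 | CNP0265715.3: cis-fused 6β,10α-bis(angeloyloxy)-8α,9α-epoxy-daucane-2β,4α-diol | C/C=C(/C)C(=O)O[C@H]1C[C@]2(C)O[C@@H]2[C@H](OC(=O)/C(C)=C\C)[C@@]2(C)[C@@H]1[C@](O)(C(C)C)C[C@@H]2O | target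

**Count**
Total step count: 19. Longest linear sequence: 16 steps (steps 1–3 and 7–19; the acylsilane branch, steps 4–6 and 7–19, is equally long).

**Steps most likely to fail**

1. Step 7. The Z-silyl group has to sit inside the boat of the oxy-Cope shift. If this slows the shift, the cyclopropanolate may open unproductively or lose stereospecificity at C6, and the hindered enolate may be protonated instead of methylated. Fallback (C6 set by inversion instead of by alkene geometry): it sets out from 7 and 4. Reduction of 7 with NaAlH2(OCH2CH2OMe)2 (anti hydroalumination of the propargylic alcohol) should give the (E)-allylic alcohol F1, and Dess–Martin oxidation the (E)-acylsilane F2, whose silyl group lies outside the boat. Annulation with the enolate of 4 and methylation as in step 7 should give the 6α-silyl hydroazulenone F3. This is carried through the operations of steps 8–13 by way of the β-diketone F4, the vinylogous triflate F5, the methyl enone alcohol F6, the 4,10-dione F7 and the isopropyl carbinol F8 to the 6α-alcohol F9. Mitsunobu esterification of F9 with 20 (PPh3, diisopropyl azodicarboxylate, toluene, 0 °C) inverts C6 and comes back to the route at 21.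

2. Step 15. Hydride delivery to C10 may show poor facial selectivity, since it rests only on the difference between the methyl group and the ketal carbon on C1; the wrong carbinol would also misdirect the epoxidation.

3. Step 12. The branched organometallic may reduce the hindered cyclopentanone by β-hydride transfer, enolise it (loss of the C5 configuration) or attack the C10 enone. Fallback (sp2 nucleophile, then hydrogenation): it sets out from 17. Isopropenylmagnesium bromide with CeCl3 (THF, −78 °C), which has no β-hydrogen to transfer and is less hindered, should give the isopropenyl carbinol F10. Hydrogenation over RhCl(PPh3)3 (H2, benzene, rt), which reduces only the 1,1-disubstituted alkene, comes back to the route at 18.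

**Further compounds**
F1 | step 7 | rac-(E)-1-(tert-butyldimethylsilyl)-3-(dimethylphenylsilyl)prop-2-en-1-ol | OC(/C=C/[Si](C)(C)c1ccccc1)[Si](C)(C)C(C)(C)C
F2 | step 7 | (E)-1-(tert-butyldimethylsilyl)-3-(dimethylphenylsilyl)prop-2-en-1-one | O=C(/C=C/[Si](C)(C)c1ccccc1)[Si](C)(C)C(C)(C)C
F3 | step 7 | C6 epimer of 13 (6α-SiMe2Ph) | C[Si](C)(c1ccccc1)[C@@H]1C=C(O[Si](C)(C)C(C)(C)C)CC(=O)[C@@]2(C)[C@@H]1[C@H](O[Si](C)(C)C(C)(C)C)CC23OCCO3
F4 | step 7 | C6 epimer of 14 | C[Si](C)(c1ccccc1)[C@@H]1CC(=O)CC(=O)[C@@]2(C)[C@@H]1[C@H](O)CC23OCCO3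
F5 | step 7 | C6 epimer of 15 | C[Si](C)(c1ccccc1)[C@@H]1CC(OS(=O)(=O)C(F)(F)F)=CC(=O)[C@@]2(C)[C@@H]1[C@H](O)CC23OCCO3
F6 | step 7 | C6 epimer of 16 | C[Si](C)(c1ccccc1)[C@@H]1CC(C)=CC(=O)[C@@]2(C)[C@@H]1[C@H](O)CC23OCCO3
F7 | step 7 | C6 epimer of 17 | C[Si](C)(c1ccccc1)[C@@H]1CC(C)=CC(=O)[C@@]2(C)[C@@H]1C(=O)CC23OCCO3
F8 | step 7 | C6 epimer of 18 | C[Si](C)(c1ccccc1)[C@@H]1CC(C)=CC(=O)[C@@]2(C)[C@@H]1[C@](O)(C(C)C)CC23OCCO3
F9 | step 7 | C6 epimer of 19 (6α-OH) | O[C@@H]1CC(C)=CC(=O)[C@@]2(C)[C@@H]1[C@](O)(C(C)C)CC23OCCO3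
F10 | step 12 | 4α-hydroxy-4β-isopropenyl analogue of 18 | C[Si](C)(c1ccccc1)[C@H]1CC(C)=CC(=O)[C@@]2(C)[C@@H]1[C@](O)(C(C)=C)CC23OCCO3
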